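The route rests on cutting two bonds of the dihydrobenzofuran at once, O1–C2 and the oxygen-bearing bond of the C3 methylene. O1, C2, C3 and that exocyclic CH2 form a three-carbon strip functionalised at both ends and flanked by the syringyl ring (on C2) and ring A (on C3), that is, a cyclopropane in disguise. Iodonium opening of an enantioenriched trans-diarylcyclopropane, whose ring A carries a free phenol ortho to the cyclopropane and a bromine para to that phenol, should form O1–C2, the CH2–I bond, the furan ring and the C2 stereocentre in one operation. Iodide and bromide are then exchanged for the two 4-hydroxybenzoate-bearing arms.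

Key step: step 7

Assumption: (E)-3-(4,4,5,5-tetramethyl-1,3,2-dioxaborolan-2-yl)prop-2-en-1-ol is a purchased reagent, and the antipode of the cobalt porphyrin that leads to the (1R,2R) cyclopropane is fixed by a small-scale test of the sense of induction.

Step 1
Reactants: 1 5-bromo-2-hydroxy-3-methoxybenzaldehyde (5-bromo-o-vanillin)
Product: 2 2-(allyloxy)-5-bromo-3-methoxybenzaldehyde
Conditions: allyl bromide, K2CO3, DMF, 50 °C
Reagents that add atoms: allyl bromide, C=CCBr
Why: Williamson etherification of the acidic salicylaldehyde phenol; allyl is chosen because it is later removed under neutral palladium catalysis, so the cyclopropane next to a free phenol never meets a proton acid.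

Step 2
Reactants: 2 2-(allyloxy)-5-bromo-3-methoxybenzaldehyde
Product: 3 2-(allyloxy)-5-bromo-1-ethenyl-3-methoxybenzene
Conditions: Ph3PCH3Br, KOtBu, THF, 0 °C to rt
Reagents that add atoms: methyltriphenylphosphonium bromide, C[P+](c1ccccc1)(c1ccccc1)c1ccccc1.[Br-]
Why: Wittig methylenation of a non-enolisable aryl aldehyde; the aryl bromide and the allyl ether are inert to the unstabilised ylide.

Step 3
Reactants: 4 syringaldehyde (4-hydroxy-3,5-dimethoxybenzaldehyde)
Product: 5 3,5-dimethoxy-4-(triisopropylsilyloxy)benzaldehyde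
Conditions: TIPSCl, imidazole, DMAP (cat.), DMF, 40 °C
Reagents that add atoms: triisopropylsilyl chloride, CC(C)[Si](Cl)(C(C)C)C(C)C
Why: imidazole-mediated silylation of the phenol; the triisopropylsilyl ether, shielded by two ortho methoxy groups, should survive carbonate, amine and aqueous phosphate in later steps and still fall to fluoride at the end.

Step 4
Reactants: 5 3,5-dimethoxy-4-(triisopropylsilyloxy)benzaldehyde
Product: 6 N'-[(E)-[3,5-dimethoxy-4-(triisopropylsilyloxy)phenyl]methylidene]-4-methylbenzenesulfonohydrazide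
Conditions: TsNHNH2, MeOH, rt
Reagents that add atoms: 4-methylbenzenesulfonohydrazide, Cc1ccc(cc1)S(=O)(=O)NN
Why: condensation of an aryl aldehyde with a sulfonyl hydrazide (hydrazone formation), which should give the crystalline E-hydrazone as a bench-stable carbene precursor.

Step 5
Reactants: 3 2-(allyloxy)-5-bromo-1-ethenyl-3-methoxybenzene; 6 N'-[(E)-[3,5-dimethoxy-4-(triisopropylsilyloxy)phenyl]methylidene]-4-methylbenzenesulfonohydrazide
Product: 8 (1R,2R)-1-[2-(allyloxy)-5-bromo-3-methoxyphenyl]-2-[3,5-dimethoxy-4-(triisopropylsilyloxy)phenyl]cyclopropane, via aryldiazomethane 7 (not isolated)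
Conditions: Co(3,5-DitBu-Xu(2'-Naph)Phyrin) (2 mol%), Cs2CO3 (2 equiv), MeOH, 40 °C
Reagents that add atoms: none
Why: Bamford–Stevens release of the aryldiazomethane and asymmetric radical cyclopropanation of the styrene by the D2-symmetric chiral amidoporphyrin complex of divalent cobalt, a known metalloradical method for styrenes with donor-type diazo reagents made in situ; stepwise radical addition and 3-exo-tet closure should favour the trans isomer, and the chiral cavity of the porphyrin sets both new stereocentres (1R,2R).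

Step 6
Reactants: 8 (1R,2R)-1-[2-(allyloxy)-5-bromo-3-methoxyphenyl]-2-[3,5-dimethoxy-4-(triisopropylsilyloxy)phenyl]cyclopropane
Product: 9 (1R,2R)-1-(5-bromo-2-hydroxy-3-methoxyphenyl)-2-[3,5-dimethoxy-4-(triisopropylsilyloxy)phenyl]cyclopropane
Conditions: Pd(PPh3)4 (5 mol%), morpholine, THF, rt
Reagents that add atoms: none
Why: Tsuji–Trost deallylation, in which zerovalent palladium ionises the aryl allyl ether and morpholine traps the allyl fragment; these neutral conditions should leave the aryl bromide (no oxidative addition with PPh3 at rt), the silyl ether and the cyclopropane untouched.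

Step 7
Reactants: 9 (1R,2R)-1-(5-bromo-2-hydroxy-3-methoxyphenyl)-2-[3,5-dimethoxy-4-(triisopropylsilyloxy)phenyl]cyclopropane
Product: 10 (2S,3S)-5-bromo-3-(iodomethyl)-7-methoxy-2-[3,5-dimethoxy-4-(triisopropylsilyloxy)phenyl]-2,3-dihydrobenzofuran
Conditions: NIS (1.2 equiv), Ph3P=S (10 mol%), CH2Cl2, −20 °C to rt, dark
Reagents that add atoms: N-iodosuccinimide, O=C1CCC(=O)N1I
Why: Proposed new method: the bulky sulfide-bound iodonium ion should engage the unsubstituted ring carbon from its open corner, the C2–CH2 σ bond then ionises toward C2 (benzylic to the para-silyloxy syringyl ring) and the ring A phenol adds to C2 on the side opposite the departing methylene while succinimide anion removes the proton. The closest known reactions are halonium-induced 1,3-difunctionalisations of arylcyclopropanes with external oxygen nucleophiles, Lewis-base-catalysed halocyclisations of cyclopropanes carrying tethered carboxylic acids or amides, and N-iodosuccinimide opening of cyclopropanated glycals by alcohols; capture by a phenol on a 1,2-diarylcyclopropane has no precedent. The furan ring closes in the 5-exo-tet mode (O1 onto C2, the broken C2–CH2 bond lying outside the new ring). C3 is not touched and carries over the configuration fixed in step 5, whereas C2 is re-formed with inversion under control of C3 through the short tether, which turns the trans cyclopropane into the trans 2,3-disubstituted product; a looser, cation-like transition state should converge on the same, less crowded trans isomer. The step needs selection of one of three ring bonds and of the cyclopropane over the arenes: only C2–CH2 cleavage can be assisted by the phenol (a cation at C3 is out of its reach and is disfavoured by the meta bromine, and attack at the aryl-bearing carbons is hindered), while the bromine blocks the position para to the phenol and the acid-free medium keeps iodination of the flanked syringyl CH positions and protonolytic opening slow.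

Step 8
Reactants: 11 4-hydroxybenzoic acid
Product: 13 4-(triisopropylsilyloxy)benzoic acid, via bis-silylated benzoate 12 (not isolated)
Conditions: TIPSCl (2.2 equiv), imidazole, DMF, rt; then K2CO3, MeOH/THF/H2O, rt; 1 M HCl to pH 4
Reagents that add atoms: triisopropylsilyl chloride, CC(C)[Si](Cl)(C(C)C)C(C)C
Why: exhaustive silylation followed by selective hydrolysis of the much more labile silyl ester, a standard way to an O-silylated hydroxybenzoic acid.

Step 9
Reactants: 10 (2S,3S)-5-bromo-3-(iodomethyl)-7-methoxy-2-[3,5-dimethoxy-4-(triisopropylsilyloxy)phenyl]-2,3-dihydrobenzofuran; 13 4-(triisopropylsilyloxy)benzoic acid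
Product: 15 [(2S,3R)-5-bromo-7-methoxy-2-[3,5-dimethoxy-4-(triisopropylsilyloxy)phenyl]-2,3-dihydrobenzofuran-3-yl]methyl 4-(triisopropylsilyloxy)benzoate, via cesium carboxylate 14 (not isolated)
Conditions: 13 (1.5 equiv), Cs2CO3 (0.75 equiv), DMF, rt; then 10, 50 °C
Reagents that add atoms: none
Why: SN2 displacement of the primary iodide by a cesium carboxylate, with the carbonate fully consumed in salt formation so that no free base remains to eliminate HI or attack the silyl ethers; C3 is not involved, and its descriptor changes from S to R only because oxygen replaces iodine.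

Step 10
Reactants: 15 [(2S,3R)-5-bromo-7-methoxy-2-[3,5-dimethoxy-4-(triisopropylsilyloxy)phenyl]-2,3-dihydrobenzofuran-3-yl]methyl 4-(triisopropylsilyloxy)benzoate; 16 (E)-3-(4,4,5,5-tetramethyl-1,3,2-dioxaborolan-2-yl)prop-2-en-1-ol
Product: 17 [(2S,3R)-5-[(E)-3-hydroxyprop-1-enyl]-7-methoxy-2-[3,5-dimethoxy-4-(triisopropylsilyloxy)phenyl]-2,3-dihydrobenzofuran-3-yl]methyl 4-(triisopropylsilyloxy)benzoate
Conditions: Pd(dppf)Cl2 (5 mol%), K3PO4, 1,4-dioxane/H2O (10:1), 60 °C, degassed
Reagents that add atoms: none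
Why: Suzuki–Miyaura coupling of the aryl bromide with an alkenylboronate with retention of the E geometry; it is placed before the allylic ester exists, so that zerovalent palladium never meets an ionisable cinnamyl ester.

Step 11
Reactants: 17 [(2S,3R)-5-[(E)-3-hydroxyprop-1-enyl]-7-methoxy-2-[3,5-dimethoxy-4-(triisopropylsilyloxy)phenyl]-2,3-dihydrobenzofuran-3-yl]methyl 4-(triisopropylsilyloxy)benzoate; 13 4-(triisopropylsilyloxy)benzoic acid
Product: 18 (E)-3-[(2S,3R)-7-methoxy-2-[3,5-dimethoxy-4-(triisopropylsilyloxy)phenyl]-3-{[4-(triisopropylsilyloxy)benzoyl]oxymethyl}-2,3-dihydrobenzofuran-5-yl]prop-2-enyl 4-(triisopropylsilyloxy)benzoate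
Conditions: DIC, DMAP (cat.), CH2Cl2, 0 °C to rt
Reagents that add atoms: none
Why: Steglich esterification of a primary allylic alcohol under neutral conditions, which avoids acid that could ionise the electron-rich cinnamyl system.

Step 12
Reactants: 18 (E)-3-[(2S,3R)-7-methoxy-2-[3,5-dimethoxy-4-(triisopropylsilyloxy)phenyl]-3-{[4-(triisopropylsilyloxy)benzoyl]oxymethyl}-2,3-dihydrobenzofuran-5-yl]prop-2-enyl 4-(triisopropylsilyloxy)benzoate
Product: 19 quiquesetinerviusin B
Conditions: TBAF (3.5 equiv), AcOH (3.5 equiv), THF, 0 °C to rt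
Reagents that add atoms: none
Why: fluoride cleavage of the three aryl silyl ethers, buffered with acetic acid so that no phenoxide forms that could cleave an ester or open the benzylic ether at C2.

Compound list
1 | 5-bromo-2-hydroxy-3-methoxybenzaldehyde (5-bromo-o-vanillin) | COc1cc(Br)cc(C=O)c1O | starting material
2 | 2-(allyloxy)-5-bromo-3-methoxybenzaldehyde | COc1cc(Br)cc(C=O)c1OCC=C | intermediate
3 | 2-(allyloxy)-5-bromo-1-ethenyl-3-methoxybenzene | COc1cc(Br)cc(C=C)c1OCC=C | intermediate
4 | syringaldehyde (4-hydroxy-3,5-dimethoxybenzaldehyde) | COc1cc(C=O)cc(OC)c1O | starting material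
5 | 3,5-dimethoxy-4-(triisopropylsilyloxy)benzaldehyde | COc1cc(C=O)cc(OC)c1O[Si](C(C)C)(C(C)C)C(C)C | intermediate
6 | N'-[(E)-[3,5-dimethoxy-4-(triisopropylsilyloxy)phenyl]methylidene]-4-methylbenzenesulfonohydrazide | COc1cc(/C=N/NS(=O)(=O)c2ccc(C)cc2)cc(OC)c1O[Si](C(C)C)(C(C)C)C(C)C | intermediate
7 | [4-(diazomethyl)-2,6-dimethoxyphenoxy]triisopropylsilane (aryldiazomethane, formed in the flask) | COc1cc(C=[N+]=[N-])cc(OC)c1O[Si](C(C)C)(C(C)C)C(C)C | intermediate
8 | (1R,2R)-1-[2-(allyloxy)-5-bromo-3-methoxyphenyl]-2-[3,5-dimethoxy-4-(triisopropylsilyloxy)phenyl]cyclopropane | COc1cc([C@@H]2C[C@H]2c3cc(Br)cc(OC)c3OCC=C)cc(OC)c1O[Si](C(C)C)(C(C)C)C(C)C | intermediate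
9 | (1R,2R)-1-(5-bromo-2-hydroxy-3-methoxyphenyl)-2-[3,5-dimethoxy-4-(triisopropylsilyloxy)phenyl]cyclopropane | COc1cc([C@@H]2C[C@H]2c3cc(Br)cc(OC)c3O)cc(OC)c1O[Si](C(C)C)(C(C)C)C(C)C | intermediate
10 | (2S,3S)-5-bromo-3-(iodomethyl)-7-methoxy-2-[3,5-dimethoxy-4-(triisopropylsilyloxy)phenyl]-2,3-dihydrobenzofuran | COc1cc([C@H]2Oc3c(OC)cc(Br)cc3[C@@H]2CI)cc(OC)c1O[Si](C(C)C)(C(C)C)C(C)C | intermediate
11 | 4-hydroxybenzoic acid | OC(=O)c1ccc(O)cc1 | starting material
12 | triisopropylsilyl 4-(triisopropylsilyloxy)benzoate (formed in the flask) | CC(C)[Si](C(C)C)(C(C)C)OC(=O)c1ccc(O[Si](C(C)C)(C(C)C)C(C)C)cc1 | intermediate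
13 | 4-(triisopropylsilyloxy)benzoic acid | OC(=O)c1ccc(O[Si](C(C)C)(C(C)C)C(C)C)cc1 | intermediate
14 | cesium 4-(triisopropylsilyloxy)benzoate (formed in the flask) | [Cs+].[O-]C(=O)c1ccc(O[Si](C(C)C)(C(C)C)C(C)C)cc1 | intermediate
15 | [(2S,3R)-5-bromo-7-methoxy-2-[3,5-dimethoxy-4-(triisopropylsilyloxy)phenyl]-2,3-dihydrobenzofuran-3-yl]methyl 4-(triisopropylsilyloxy)benzoate | COc1cc([C@H]2Oc3c(OC)cc(Br)cc3[C@@H]2COC(=O)c2ccc(O[Si](C(C)C)(C(C)C)C(C)C)cc2)cc(OC)c1O[Si](C(C)C)(C(C)C)C(C)C | intermediate
16 | (E)-3-(4,4,5,5-tetramethyl-1,3,2-dioxaborolan-2-yl)prop-2-en-1-ol | OC/C=C/B1OC(C)(C)C(C)(C)O1 | starting material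
17 | [(2S,3R)-5-[(E)-3-hydroxyprop-1-enyl]-7-methoxy-2-[3,5-dimethoxy-4-(triisopropylsilyloxy)phenyl]-2,3-dihydrobenzofuran-3-yl]methyl 4-(triisopropylsilyloxy)benzoate | COc1cc([C@H]2Oc3c(OC)cc(/C=C/CO)cc3[C@@H]2COC(=O)c2ccc(O[Si](C(C)C)(C(C)C)C(C)C)cc2)cc(OC)c1O[Si](C(C)C)(C(C)C)C(C)C | intermediate
18 | (E)-3-[(2S,3R)-7-methoxy-2-[3,5-dimethoxy-4-(triisopropylsilyloxy)phenyl]-3-{[4-(triisopropylsilyloxy)benzoyl]oxymethyl}-2,3-dihydrobenzofuran-5-yl]prop-2-enyl 4-(triisopropylsilyloxy)benzoate | COc1cc([C@H]2Oc3c(OC)cc(/C=C/COC(=O)c4ccc(O[Si](C(C)C)(C(C)C)C(C)C)cc4)cc3[C@@H]2COC(=O)c2ccc(O[Si](C(C)C)(C(C)C)C(C)C)cc2)cc(OC)c1O[Si](C(C)C)(C(C)C)C(C)C | intermediate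
19 | quiquesetinerviusin B, (2S,3R) | COc1cc([C@H]2Oc3c(OC)cc(/C=C/COC(=O)c4ccc(O)cc4)cc3[C@@H]2COC(=O)c2ccc(O)cc2)cc(OC)c1O | target

Total step count: 12. Longest linear sequence: 9 steps (steps 1, 2, 5, 6, 7, 9, 10, 11, 12 from 1; the same length from 4 through steps 3, 4, 5).

Steps most likely to fail

Step 7 (Proposed new method). The iodonium ion may attack an aryl-bearing ring carbon and cleave the C2–C3 bond, which would lead to six-membered (flavan-type) closure. The ring may also ionise toward C3, which the phenol cannot trap. Iodination of the syringyl ring may outrun ring opening, and a free cation at C2 may erode the trans relationship. The fallback uses known chemistry only, sets out from 1 and 5 and comes back at 15. Aldehyde 5 is reduced (NaBH4, MeOH) to 3,5-dimethoxy-4-(triisopropylsilyloxy)benzyl alcohol F1. Mitsunobu etherification of phenol 1 with it (PPh3, DIAD, THF) gives aryl benzyl ether aldehyde F2. Wittig reaction with (methoxymethyl)triphenylphosphonium chloride and KHMDS gives enol ether F3 as an E/Z mixture, and PCC oxidation of the enol ether gives methyl arylacetate F4. Diazo transfer (4-acetamidobenzenesulfonyl azide, DBU, MeCN) gives aryldiazoacetate F5. Enantioselective intramolecular carbenoid C–H insertion into the benzylic ether methylene follows, with the dirhodium tetracarboxylate Rh2(S-PTTL)4 or its antipode (whichever gives 2S) in toluene at −78 °C. This is an established entry to cis-2-aryl-2,3-dihydrobenzofuran-3-carboxylates and should give cis ester F6 with C2 set by the catalyst. Base epimerisation at C3 (cat. NaOMe, MeOH, 0 °C) should give the more stable trans ester F7. LiBH4 reduction gives alcohol F8, and esterification with 13 (DIC, DMAP, CH2Cl2) gives 15. This bypasses the cyclopropane, the iodide and step 9.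

Step 5. Facial selectivity may be poor at the hindered ortho-alkoxystyrene. The benzylic radical intermediate may abstract hydrogen from the allyloxy methylene. The diazo compound may dimerise to azine, and the silyl ether may undergo slow methanolysis.

Step 9. The carboxylate may cause E2 loss of HI, followed by isomerisation of the exocyclic alkene into the aromatic benzofuran. Silyl transfer from the phenol oxygen to carboxylate may lead to phenoxide alkylation, and substitution at the β-branched carbon may be slow. The fallback replaces the SN2 reaction by radical oxygenation and acylation, sets out from 10 and comes back at 15. Tin-hydride-mediated iodine abstraction in the presence of excess TEMPO (Bu3SnH, TEMPO, toluene, 70 °C) should give alkoxyamine F9. Reductive N–O cleavage (Zn, AcOH/THF/H2O) should give alcohol F8, which is esterified with 13 (DIC, DMAP, CH2Cl2) to 15.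

Further compounds
F1 | step 7 | 3,5-dimethoxy-4-(triisopropylsilyloxy)benzyl alcohol | COc1cc(CO)cc(OC)c1O[Si](C(C)C)(C(C)C)C(C)C
F2 | step 7 | 5-bromo-2-{[3,5-dimethoxy-4-(triisopropylsilyloxy)benzyl]oxy}-3-methoxybenzaldehyde | COc1cc(Br)cc(C=O)c1OCc1cc(OC)c(O[Si](C(C)C)(C(C)C)C(C)C)c(OC)c1
F3 | step 7 | 5-bromo-2-{[3,5-dimethoxy-4-(triisopropylsilyloxy)benzyl]oxy}-3-methoxy-1-(2-methoxyethenyl)benzene (E/Z mixture) | COC=Cc1cc(Br)cc(OC)c1OCc1cc(OC)c(O[Si](C(C)C)(C(C)C)C(C)C)c(OC)c1
F4 | step 7 | methyl 2-(5-bromo-2-{[3,5-dimethoxy-4-(triisopropylsilyloxy)benzyl]oxy}-3-methoxyphenyl)acetate | COC(=O)Cc1cc(Br)cc(OC)c1OCc1cc(OC)c(O[Si](C(C)C)(C(C)C)C(C)C)c(OC)c1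
F5 | step 7 | methyl 2-(5-bromo-2-{[3,5-dimethoxy-4-(triisopropylsilyloxy)benzyl]oxy}-3-methoxyphenyl)-2-diazoacetate | COC(=O)C(=[N+]=[N-])c1cc(Br)cc(OC)c1OCc1cc(OC)c(O[Si](C(C)C)(C(C)C)C(C)C)c(OC)c1
F6 | step 7 | methyl (2S,3R)-5-bromo-7-methoxy-2-[3,5-dimethoxy-4-(triisopropylsilyloxy)phenyl]-2,3-dihydrobenzofuran-3-carboxylate (cis) | COc1cc([C@H]2Oc3c(OC)cc(Br)cc3[C@H]2C(=O)OC)cc(OC)c1O[Si](C(C)C)(C(C)C)C(C)C
F7 | step 7 | methyl (2S,3S)-5-bromo-7-methoxy-2-[3,5-dimethoxy-4-(triisopropylsilyloxy)phenyl]-2,3-dihydrobenzofuran-3-carboxylate (trans) | COc1cc([C@H]2Oc3c(OC)cc(Br)cc3[C@@H]2C(=O)OC)cc(OC)c1O[Si](C(C)C)(C(C)C)C(C)C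
F8 | step 7 | [(2S,3R)-5-bromo-7-methoxy-2-[3,5-dimethoxy-4-(triisopropylsilyloxy)phenyl]-2,3-dihydrobenzofuran-3-yl]methanol | COc1cc([C@H]2Oc3c(OC)cc(Br)cc3[C@@H]2CO)cc(OC)c1O[Si](C(C)C)(C(C)C)C(C)C
F9 | step 9 | 1-{[(2S,3R)-5-bromo-7-methoxy-2-[3,5-dimethoxy-4-(triisopropylsilyloxy)phenyl]-2,3-dihydrobenzofuran-3-yl]methoxy}-2,2,6,6-tetramethylpiperidine | COc1cc([C@H]2Oc3c(OC)cc(Br)cc3[C@@H]2CON2C(C)(C)CCCC2(C)C)cc(OC)c1O[Si](C(C)C)(C(C)C)C(C)C
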